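**Retrosynthetic overview**

1. Selaginellin 23 ⇐ acid-induced loss of five MOM groups and of water from triaryl carbinol 21 ⇐ aryllithium 20 + diaryl ketone 18 ⇐ Suzuki–Miyaura (C–Cl) and Sonogashira (C–Br) couplings on the 2-bromo-6-chlorobenzophenone 13.
2. Key disconnection: the para-oxygenated ring on the methide carbon ⇐ 5-aroyl-2-pyrone 7 + 1,1-dimethoxyethylene 8 (inverse-demand Diels–Alder, loss of CO2 and MeOH). Pyrone C3, C4, C5, C6 become C6, C5, C4, C3 of the cyclohexadienone, the acetal carbon becomes C1 (C=O) and its CH2 becomes C2. The new bonds are therefore C1–C6 and C2–C3, and the carboxyl carbon of coumalic acid becomes the methide carbon.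
3. Enabling feature: in the cyclohexadienone ring the oxygen-bearing C1 lies para to C4, the carbon bonded to the exocyclic methide carbon. With the methide carbon held at the ketone level, this is the acyl-at-C5 pattern of a coumalic acid pyrone, whose acyl group makes pyrone C6 the electrophilic diene terminus. The cyclohexadienone and 4-hydroxyphenyl rings on the methide carbon exchange roles by degenerate proton transfer, so the ring can be built as an anisole and carried as a protected phenol.
4. 7 ⇐ coumalyl chloride 4 + arylzinc 6, from deprotonation of 2 at the C–H between Br and Cl. Temporary elements removed later: lactone bridge (as CO2, step 4), O-methyl (step 5), ketone oxidation level (steps 10 and 11).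
5. Ring order: central benzene ring bought (1) → pyrone ring attached (step 3) and converted into the first oxygenated ring (step 4) → tolane ring (step 8) → biaryl ring (step 9) → last oxygenated ring (step 10) → quinone methide (step 11).

Key step: step 4

Remark: compounds 1, 3, 8, 14, 17 and 19 are taken as catalogue compounds; the target has no stereocenter, and the quinone methide is the neutral dehydrated form of its para-hydroxyphenyl carbinol.

**Step 1**
Reactants: 1 (2-bromo-4-chlorophenyl)methanol
Product: 2 2-bromo-4-chloro-1-[(methoxymethoxy)methyl]benzene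
Conditions: MOMCl, iPr2NEt, CH2Cl2, 0 °C → rt
Reagents that add atoms: chloromethyl methyl ether (MOMCl), COCCl
Why: O-alkylation of the primary alcohol with the α-chloro ether (MOM acetal formation) should be clean, and the acetal tolerates the lithium amide, the organozinc, the neutral cycloaddition and the chloride demethylation that follow.

**Step 2**
Reactants: 3 coumalic acid (2-oxo-2H-pyran-5-carboxylic acid)
Product: 4 coumalyl chloride (2-oxo-2H-pyran-5-carbonyl chloride)
Conditions: SOCl2, cat. DMF, 75 °C; volatiles removed
Reagents that add atoms: thionyl chloride, O=S(Cl)Cl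
Why: Acid chloride formation with thionyl chloride; the vinylogous pyrone lactone should not be opened under anhydrous acidic conditions.

**Step 3**
Reactants: 2 2-bromo-4-chloro-1-[(methoxymethoxy)methyl]benzene; 4 coumalyl chloride
Product: 7 5-{2-bromo-6-chloro-3-[(methoxymethoxy)methyl]benzoyl}-2H-pyran-2-one, via aryllithium 5 (not isolated), via arylzinc chloride 6 (not isolated)
Conditions: lithium 2,2,6,6-tetramethylpiperidide (LiTMP), THF, −78 °C; ZnCl2, −78 → 0 °C; then 4, Pd(PPh3)4 (5 mol %), 0 °C → rt
Reagents that add atoms: none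
Why: The ring C–H flanked by Br and Cl is the most acidic site and should be removed by the hindered amide (deprotonative lithiation between two halogens), transmetalation to zinc suppresses aryne formation, and the Negishi acylation catalyzed by zerovalent palladium joins the arylzinc to the acid chloride, while neither the zinc reagent nor the liberated hindered amine attacks the pyrone.

**Step 4 (key step)**
Reactants: 7 5-{2-bromo-6-chloro-3-[(methoxymethoxy)methyl]benzoyl}-2H-pyran-2-one; 8 1,1-dimethoxyethylene
Product: 11 {2-bromo-6-chloro-3-[(methoxymethoxy)methyl]phenyl}(4-methoxyphenyl)methanone, via bridged lactone 9 (not isolated), via cyclohexadiene ketal 10 (not isolated)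
Conditions: 8 (3 equiv), toluene, 80 °C, sealed tube
Reagents that add atoms: none
Why: The 5-aroyl-2-pyrone is an electron-poor diene across C3–C6 and the ketene acetal an electron-rich dienophile, so an inverse-electron-demand Diels–Alder reaction should occur in which the nucleophilic CH2 terminus bonds to pyrone C6 (β to the C5 acyl group, α to the ring oxygen) and the acetal carbon bonds to C3, giving bridged lactone 9. Retro-Diels–Alder loss of CO2 from 9 gives cyclohexadiene ketal 10, whose ring CH2 is vinylogously acidified by the ketone, so loss of methanol aromatizes it to the 4-methoxyphenyl ketone. The closest known reaction type is the conversion of coumalate esters (5-alkoxycarbonyl-2-pyrones) with ketene acetals into 4-alkoxybenzoates. One six-membered carbocycle is closed, by intermolecular [4+2] cycloaddition followed by extrusion of the CO2 bridge. The two bridgehead stereocenters of 9 are fixed only relative to each other by the suprafacial addition and are erased on aromatization, so no stereocontrol is needed. The step needs regioselectivity (oxygen para to the acyl-bearing carbon), secured by the C5 acyl group that makes C6 the electrophilic diene terminus, and chemoselectivity over the ketone, the aryl halides and the acetal, secured by the neutral thermal conditions.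

**Step 5**
Reactants: 11 {2-bromo-6-chloro-3-[(methoxymethoxy)methyl]phenyl}(4-methoxyphenyl)methanone
Product: 12 {2-bromo-6-chloro-3-[(methoxymethoxy)methyl]phenyl}(4-hydroxyphenyl)methanone
Conditions: LiCl (5 equiv), DMF, 150 °C; then cold dilute aq. HCl to pH 4
Reagents that add atoms: none
Why: Nucleophilic demethylation: SN2 attack of chloride on the O-methyl group of an anisole activated by the para aroyl group (the 4-acylphenoxide is a good leaving group), under conditions that should leave the MOM acetal and the weakly activated ring halides alone.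

**Step 6**
Reactants: 12 {2-bromo-6-chloro-3-[(methoxymethoxy)methyl]phenyl}(4-hydroxyphenyl)methanone
Product: 13 {2-bromo-6-chloro-3-[(methoxymethoxy)methyl]phenyl}[4-(methoxymethoxy)phenyl]methanone
Conditions: MOMCl, iPr2NEt, CH2Cl2, 0 °C → rt
Reagents that add atoms: chloromethyl methyl ether (MOMCl), COCCl
Why: MOM ether formation on the acidic 4-acylphenol gives a ketone that is not deactivated by a para phenoxide and an oxygen protecting group that falls in the final acid step.

**Step 7**
Reactants: 14 4-ethynylphenol
Product: 15 1-ethynyl-4-(methoxymethoxy)benzene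
Conditions: MOMCl, iPr2NEt, CH2Cl2, 0 °C → rt
Reagents that add atoms: chloromethyl methyl ether (MOMCl), COCCl
Why: MOM ether formation on the phenol; the terminal alkyne C–H is not touched by the amine base.

**Step 8**
Reactants: 13 {2-bromo-6-chloro-3-[(methoxymethoxy)methyl]phenyl}[4-(methoxymethoxy)phenyl]methanone; 15 1-ethynyl-4-(methoxymethoxy)benzene
Product: 16 {6-chloro-3-[(methoxymethoxy)methyl]-2-{[4-(methoxymethoxy)phenyl]ethynyl}phenyl}[4-(methoxymethoxy)phenyl]methanone
Conditions: PdCl2(PPh3)2 (5 mol %), CuI (10 mol %), Et3N/DMF, 80 °C, degassed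
Reagents that add atoms: none
Why: Sonogashira coupling, in which oxidative addition should take place at the weaker C–Br bond of the electron-poor ring while the C–Cl bond is inert to the triphenylphosphine–palladium catalyst.

**Step 9**
Reactants: 16 (chloro alkynyl ketone from step 8); 17 [4-(methoxymethoxy)phenyl]boronic acid
Product: 18 {4'-(methoxymethoxy)-4-[(methoxymethoxy)methyl]-3-{[4-(methoxymethoxy)phenyl]ethynyl}biphenyl-2-yl}[4-(methoxymethoxy)phenyl]methanone
Conditions: Pd(OAc)2 (5 mol %), SPhos (10 mol %), K3PO4, toluene/H2O (10:1), 100 °C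
Reagents that add atoms: none
Why: Suzuki–Miyaura coupling of an aryl chloride bearing one ortho substituent, for which the electron-rich dialkylbiarylphosphine ligand is chosen; the internal alkyne, the ketone and the MOM ethers are stable to the mild base.

**Step 10**
Reactants: 18 (tetra-MOM diaryl ketone from step 9); 19 1-bromo-4-(methoxymethoxy)benzene
Product: 21 {4'-(methoxymethoxy)-4-[(methoxymethoxy)methyl]-3-{[4-(methoxymethoxy)phenyl]ethynyl}biphenyl-2-yl}bis[4-(methoxymethoxy)phenyl]methanol, via aryllithium 20 (not isolated)
Conditions: 19 (3 equiv), n-BuLi, THF, −78 °C; then 18, −78 → 0 °C; H2O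
Reagents that add atoms: none
Why: Bromine–lithium exchange and 1,2-addition of the aryllithium to the non-enolizable diaryl ketone; the carbinol carbon receives a second 4-(methoxymethoxy)phenyl group identical to the first and is therefore no stereocenter.

**Step 11**
Reactants: 21 (penta-MOM triaryl carbinol from step 10)
Product: 23 selaginellin, via deprotected carbinol 22 (not isolated)
Conditions: HCl (3 M) in MeOH/THF (1:1), 40 °C; then aq. NaHCO3 to pH 6–7
Reagents that add atoms: none
Why: Acid-catalyzed acetal exchange with methanol removes the five MOM groups, and the carbinol with two para-hydroxyphenyl groups ionizes and loses water to the quinone methide (fuchsone formation); the temperature is kept low so that the stabilized cation does not close onto the neighbouring aryl ring, and no stereocenter is involved.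

**Compound list**

1 | (2-bromo-4-chlorophenyl)methanol | OCc1ccc(Cl)cc1Br | starting material
2 | 2-bromo-4-chloro-1-[(methoxymethoxy)methyl]benzene | COCOCc1ccc(Cl)cc1Br | intermediate
3 | coumalic acid (2-oxo-2H-pyran-5-carboxylic acid) | OC(=O)C1=COC(=O)C=C1 | starting material
4 | coumalyl chloride (2-oxo-2H-pyran-5-carbonyl chloride) | ClC(=O)C1=COC(=O)C=C1 | intermediate
5 | {2-bromo-6-chloro-3-[(methoxymethoxy)methyl]phenyl}lithium | [Li]c1c(Cl)ccc(COCOC)c1Br | intermediate
6 | chlorido{2-bromo-6-chloro-3-[(methoxymethoxy)methyl]phenyl}zinc | Cl[Zn]c1c(Cl)ccc(COCOC)c1Br | intermediate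
7 | 5-{2-bromo-6-chloro-3-[(methoxymethoxy)methyl]benzoyl}-2H-pyran-2-one | COCOCc1ccc(Cl)c(C(=O)C2=COC(=O)C=C2)c1Br | intermediate
8 | 1,1-dimethoxyethylene (ketene dimethyl acetal) | C=C(OC)OC | starting material
9 | 6-{2-bromo-6-chloro-3-[(methoxymethoxy)methyl]benzoyl}-8,8-dimethoxy-2-oxabicyclo[2.2.2]oct-5-en-3-one (racemate, one enantiomer drawn; the two bridgeheads are fixed relative to each other by the bicycle) | O=C1O[C@@H]2CC(OC)(OC)[C@H]1C=C2C(=O)c3c(Cl)ccc(COCOC)c3Br | intermediate
10 | {2-bromo-6-chloro-3-[(methoxymethoxy)methyl]phenyl}(4,4-dimethoxycyclohexa-1,5-dien-1-yl)methanone | COC1(OC)CC=C(C(=O)c2c(Cl)ccc(COCOC)c2Br)C=C1 | intermediate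
11 | {2-bromo-6-chloro-3-[(methoxymethoxy)methyl]phenyl}(4-methoxyphenyl)methanone | COCOCc1ccc(Cl)c(C(=O)c2ccc(OC)cc2)c1Br | intermediate
12 | {2-bromo-6-chloro-3-[(methoxymethoxy)methyl]phenyl}(4-hydroxyphenyl)methanone | COCOCc1ccc(Cl)c(C(=O)c2ccc(O)cc2)c1Br | intermediate
13 | {2-bromo-6-chloro-3-[(methoxymethoxy)methyl]phenyl}[4-(methoxymethoxy)phenyl]methanone | COCOCc1ccc(Cl)c(C(=O)c2ccc(OCOC)cc2)c1Br | intermediate
14 | 4-ethynylphenol | C#Cc1ccc(O)cc1 | starting material
15 | 1-ethynyl-4-(methoxymethoxy)benzene | COCOc1ccc(C#C)cc1 | intermediate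
16 | {6-chloro-3-[(methoxymethoxy)methyl]-2-{[4-(methoxymethoxy)phenyl]ethynyl}phenyl}[4-(methoxymethoxy)phenyl]methanone | COCOCc1ccc(Cl)c(C(=O)c2ccc(OCOC)cc2)c1C#Cc1ccc(OCOC)cc1 | intermediate
17 | [4-(methoxymethoxy)phenyl]boronic acid | COCOc1ccc(B(O)O)cc1 | starting material
18 | {4'-(methoxymethoxy)-4-[(methoxymethoxy)methyl]-3-{[4-(methoxymethoxy)phenyl]ethynyl}biphenyl-2-yl}[4-(methoxymethoxy)phenyl]methanone | COCOCc1ccc(-c2ccc(OCOC)cc2)c(C(=O)c2ccc(OCOC)cc2)c1C#Cc1ccc(OCOC)cc1 | intermediate
19 | 1-bromo-4-(methoxymethoxy)benzene | COCOc1ccc(Br)cc1 | starting material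
20 | [4-(methoxymethoxy)phenyl]lithium | [Li]c1ccc(OCOC)cc1 | intermediate
21 | {4'-(methoxymethoxy)-4-[(methoxymethoxy)methyl]-3-{[4-(methoxymethoxy)phenyl]ethynyl}biphenyl-2-yl}bis[4-(methoxymethoxy)phenyl]methanol | COCOCc1ccc(-c2ccc(OCOC)cc2)c(C(O)(c2ccc(OCOC)cc2)c2ccc(OCOC)cc2)c1C#Cc1ccc(OCOC)cc1 | intermediate
22 | {4'-hydroxy-4-(hydroxymethyl)-3-[(4-hydroxyphenyl)ethynyl]biphenyl-2-yl}bis(4-hydroxyphenyl)methanol | OCc1ccc(-c2ccc(O)cc2)c(C(O)(c2ccc(O)cc2)c2ccc(O)cc2)c1C#Cc1ccc(O)cc1 | intermediate
23 | selaginellin, 4-[{3-(hydroxymethyl)-6-(4-hydroxyphenyl)-2-[(4-hydroxyphenyl)ethynyl]phenyl}(4-hydroxyphenyl)methylidene]cyclohexa-2,5-dien-1-one | O=C1C=CC(=C(c2ccc(O)cc2)c2c(-c3ccc(O)cc3)ccc(CO)c2C#Cc2ccc(O)cc2)C=C1 | target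

**Step count and risks**

Total step count: 11. Longest linear sequence: 9 steps (1, 3, 4, 5, 6, 8, 9, 10, 11) from (2-bromo-4-chlorophenyl)methanol.

Steps most likely to fail:

Step 3. Lithium halide may be eliminated from the ortho-haloaryllithium (aryne formation) before transmetalation. Alternatively, acyl transfer from the doubly ortho-substituted arylzinc may be so slow that the pyrone acid chloride is consumed by decarbonylation at palladium or by attack at pyrone C6. The fallback reverses the polarity at the ketone carbon; it sets out from 2 and returns at 7. Compound 2 is lithiated as before and quenched at −78 °C with CO2 to give 2-bromo-6-chloro-3-[(methoxymethoxy)methyl]benzoic acid F1. This is converted under neutral conditions with 1-chloro-N,N,2-trimethylprop-1-en-1-amine into 2-bromo-6-chloro-3-[(methoxymethoxy)methyl]benzoyl chloride F2. In parallel, 5-(trimethylstannyl)-2H-pyran-2-one F3 is made from the catalogue compound 5-bromo-2H-pyran-2-one, Me3SnSnMe3 and Pd(PPh3)4. Stille acylation of F2 with F3 (PdCl2(PPh3)2, toluene, 80 °C) should then give 7 without any carbanion meeting the pyrone.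

Step 5. Demethylation may be too slow at a temperature at which the ring halides begin to be exchanged (by chloride, or by dimethylamine from DMF) or the MOM acetal is lost. The fallback accepts loss of the acetal and rebuilds it; it sets out from 11 and returns at 13, so it also replaces step 6. BBr3 (CH2Cl2, −78 → 0 °C) should cleave the aryl methyl ether and turn the benzylic MOM ether into the bromide, giving [2-bromo-3-(bromomethyl)-6-chlorophenyl](4-hydroxyphenyl)methanone F4. Silver-assisted hydrolysis (AgNO3, acetone/H2O, 50 °C) should give [2-bromo-6-chloro-3-(hydroxymethyl)phenyl](4-hydroxyphenyl)methanone F5. Double protection (MOMCl, iPr2NEt, CH2Cl2, 40 °C) then gives 13.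

Step 8. Oxidative addition at the C–Br bond flanked by the aroyl and the CH2OMOM group may be slow, so that the copper acetylide of 15 is consumed by Glaser-type homocoupling. The fallback builds the diarylalkyne in two C–C bond formations; it sets out from 13 and returns at 16. Sonogashira coupling of 13 with a large excess of ethynyltrimethylsilane (sealed tube) should give {6-chloro-3-[(methoxymethoxy)methyl]-2-[(trimethylsilyl)ethynyl]phenyl}[4-(methoxymethoxy)phenyl]methanone F6. K2CO3 in MeOH gives the terminal alkyne {6-chloro-2-ethynyl-3-[(methoxymethoxy)methyl]phenyl}[4-(methoxymethoxy)phenyl]methanone F7. A second Sonogashira coupling of F7 with 1-iodo-4-(methoxymethoxy)benzene F8 (made from 4-iodophenol and MOMCl, iPr2NEt) gives 16, the oxidative addition now taking place at an unhindered aryl iodide.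

**Further compounds**

F1 | step 3 | 2-bromo-6-chloro-3-[(methoxymethoxy)methyl]benzoic acid | COCOCc1ccc(Cl)c(C(=O)O)c1Br
F2 | step 3 | 2-bromo-6-chloro-3-[(methoxymethoxy)methyl]benzoyl chloride | COCOCc1ccc(Cl)c(C(=O)Cl)c1Br
F3 | step 3 | 5-(trimethylstannyl)-2H-pyran-2-one | C[Sn](C)(C)C1=COC(=O)C=C1
F4 | step 5 | [2-bromo-3-(bromomethyl)-6-chlorophenyl](4-hydroxyphenyl)methanone | BrCc1ccc(Cl)c(C(=O)c2ccc(O)cc2)c1Br
F5 | step 5 | [2-bromo-6-chloro-3-(hydroxymethyl)phenyl](4-hydroxyphenyl)methanone | OCc1ccc(Cl)c(C(=O)c2ccc(O)cc2)c1Br
F6 | step 8 | {6-chloro-3-[(methoxymethoxy)methyl]-2-[(trimethylsilyl)ethynyl]phenyl}[4-(methoxymethoxy)phenyl]methanone | COCOCc1ccc(Cl)c(C(=O)c2ccc(OCOC)cc2)c1C#C[Si](C)(C)C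
F7 | step 8 | {6-chloro-2-ethynyl-3-[(methoxymethoxy)methyl]phenyl}[4-(methoxymethoxy)phenyl]methanone | COCOCc1ccc(Cl)c(C(=O)c2ccc(OCOC)cc2)c1C#C
F8 | step 8 | 1-iodo-4-(methoxymethoxy)benzene | COCOc1ccc(I)cc1
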